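Remark: atoms carry eremophilane numbers (ring A = C1–C5 and C10, ring B = C5–C10, C11–C13 on C7, C14 on C5, C15 on C4). The 2-methylbutanoyl stereocentre is R as drawn, so purchased (R)-2-methylbutanoic acid is assumed. In the systematic names of bicyclic compounds, naphthalene locants 4, 4a, 6, 7, 8, 8a stand for C4, C5, C7, C8, C9, C10.

## Analysis of the target

The target is a cis-fused decalin of the eremophilane type. Ring A (C1–C5, C10) carries the C2 ketone and the C15 methyl on C4. Ring B (C5–C10) carries the angular C14 methyl on C5, an isopropenyl group on C7, an (R)-2-methylbutanoate on O8 and a tiglate on O9. The six ring stereocentres are 4S, 5R, 7R, 8R, 9S, 10S: C14, C15 and H10 share one face, O8 and O9 share the other and are cis to each other, and the isopropenyl group is trans to O8. The C4 (tertiary)–C5 (quaternary)–C10 triad is flanked by three further contiguous stereocentres on ring B, and O9 is cis to C1, on the concave side, where an external reagent would not easily place it. Sensitive points are the two different esters on a cis-diol (acyl migration once one hydroxyl is free), the epimerisable α-carbon of the 2-methylbutanoate, the isopropenyl group, and any precursor with a C11 ketone β to the O8 substituent. The strategy rests on one feature: a tiglate on O9 already holds C6, C5, C14, C4 and C15 with the right alkene geometry, and O9 sits on C9 next to C10. This ester can therefore act as a tethered dienophile toward a C10=C1–C2(OSi)=C3 diene and close ring A across C3–C4 and C5–C10. The tiglate is used twice: once as skeleton, once at the end as the ester.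

## Retrosynthetic reasoning

Esters and C2 mask. Target 27 is the deketalised form of 26, which comes from alcohol 24 and acid 25; 24 is 23 without its PMB group. The tiglate goes on first (19 + 9 → 21) because O9 is the hydroxyl that is free once ring B is closed. O8 is a PMB ether rather than a silyl ether: it cannot migrate to O9, it is a poor β-leaving group next to the C11 ketone, and it comes off under neutral oxidative conditions beside the tiglate.

C11=C13. The isopropenyl group of 23 is cut to the acetyl group of 22, because a methyl ketone on C7 is what an aldol ring closure delivers. C2 is also a ketone at that point, so it is masked first (22 from 21); with O9 acylated no hydroxyl can interfere with ketal formation.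

C7–H. Ketone 19 is traced to enone 18. Equilibration at C7 is not relied on, because both chair forms of this cis-decalin carry a syn-axial interaction and the preference for the equatorial acetyl group is expected to be small. The O9 hydroxyl on the same face as the required H7 is used instead to direct hydrogenation.

C6–C7. Ring B is opened at the enone double bond (18 from 16). C6 sits on the quaternary centre and cannot enolise, and C7 is the only α-carbon that reaches it through a six-membered ring. The C6 aldehyde is carried as lactol 15/16, obtained by partial reduction of lactone 14, so no separate oxidation at C6 is needed.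

C3–C4 and C5–C10 (key). Lactone 14 is cut back to dienyl tiglate 13. The cut is made here because it removes ring A, the lactone and the C4, C5, C10 stereocentres at once and leaves an acyclic precursor with only the two sugar-derived stereocentres. The chain linking C10 and C5 is C9–O9–C6, three atoms, a 1,3,8-nonatriene pattern.

Precursor. Diene 13 is the silyl dienol ether of enone 12. The C11 ketone of 12 is ketal-masked so that only one ketone is enolised. 12 comes from diketone 11 (Wacker oxidation of the terminal alkene of 10), and 10 from alcohol 8 and tiglic acid 9.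

Chiral pool. Enone 8 is cut at C10=C1 into diol 5 and ylide 6. Diol 5 goes back through 4, 3 and 2 to 2-deoxy-L-ribose 1, which supplies C11, C7, C8, C9 and C10 with both stereocentres. O8 and O9 are told apart by the terminal acetonide of 3.

## Alternatives that were turned down

Alternative 1: C5–C6 is cut. A ring-A precursor A2 (exocyclic C5=C14 alkene, C2 ketal, acetonide-protected C8/C9 chain on C10 ending in an α-methylene ketone) would be treated with Fe(acac)3 and PhSiH3. Hydrogen-atom transfer to C14 gives a tertiary C5 radical, which is captured by the enone terminus C6 to give decalin A1.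
- For: the quaternary centre forms under mild, chemoselective, polarity-matched conditions, and A1 already has the C11 ketone and both oxygens. After the key step this route is probably shorter than the chosen one.
- Against: the C5 configuration (C14 cis to C15 and to H10) must come from face selection on a nearly planar radical with only the C4 methyl and the C10 chain as bias. C7 is set by an unselective quench. The acetonide ties O8 and O9 together, so the two different esters would need selective mono-acylation of a cis-diol.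
- Comparison: the chosen route transfers alkene geometry stereospecifically to C4/C5 and distinguishes O8 from O9 from step 2 on.

Alternative 2: C5–C6 and C9–C10 are cut. The 2-methylcyclohexenone A4 would be combined with 1-methoxy-3-(trimethylsilyloxy)buta-1,3-diene A5 (heat or ZnCl2); acid work-up gives the cis-fused enedione A3.
- For: this is the most convergent route, and it reaches a cis-decalin with the angular methyl in fewer steps than the chosen route. On brevity to the bicycle it is stronger.
- Against: the α-methyl enone is a reluctant dienophile and facial control by the remote C2 silyloxy group is weak. A3 is oxygenated at the wrong places: C4 is a ketone where the methyl stereocentre is needed, C9 carries no oxygen, and C7 (the enone α-carbon) lacks its three-carbon unit.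
- Comparison: C4, C7, C8 and C9 and the O8/O9 distinction would all have to be added by substrate control on a flexible cis-decalin, likely a dozen or more steps. The chosen route brings C8/C9 from the sugar and sets C4 in the cycloaddition.

Alternative 3: C9–C10 is cut. Enone-aldehyde A7 (C2 ketone, C1=C10 alkene, quaternary C5 bearing the C6–C7(isopropenyl)–C8(OTBS)–C9 aldehyde chain) would be reduced at a carbon or lead cathode (Et4NOTs, dimethyl malonate as proton source), coupling C10 with C9 to give hydroxy decalin A6.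
- For: A6 has O8 and O9 already differentiated and is three steps from the target, the shortest endgame of all.
- Against: the two new centres must come out with a cis fusion and with the hydroxyl cis to C1; reductive couplings of this kind tend to place the new hydroxyl trans to the ketone-bearing branch. A7 itself is hard to make: a quaternary C5 next to C4 and remote C7/C8 stereocentres related across C6 without a ring, plus an epimerisable α-silyloxy aldehyde.
- Comparison: the chosen route gives up the short endgame but fixes the O9/C10 relation by delivering the dienophile through O9.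

Key step: step 10

## Route

Step 1
Reactants: 1 2-deoxy-L-ribose
Product: 2 (2S,3R)-hex-5-ene-1,2,3-triol
Conditions: Ph3PCH3Br, KOtBu, THF, 0 °C → reflux
Reagents that add atoms: methyltriphenylphosphonium bromide, C[P+](c1ccccc1)(c1ccccc1)c1ccccc1.[Br-]
Why: Wittig methylenation of the aldehyde form of the free sugar (lactol–aldehyde equilibrium), an established reaction of unprotected 2-deoxypentoses; the two stereocentres (later C8 and C9) are untouched.

Step 2
Reactants: 2 (2S,3R)-hex-5-ene-1,2,3-triol
Product: 3 (1R)-1-[(4S)-2,2-dimethyl-1,3-dioxolan-4-yl]but-3-en-1-ol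
Conditions: Me2C(OMe)2, TsOH (cat.), acetone, rt
Reagents that add atoms: 2,2-dimethoxypropane, COC(C)(C)OC
Why: Acetonide formation under thermodynamic control; the terminal monosubstituted dioxolane is favoured over the cis-disubstituted internal dioxolane and the 1,3-dioxane, so only the future O8 hydroxyl stays free.

Step 3
Reactants: 3 (1R)-1-[(4S)-2,2-dimethyl-1,3-dioxolan-4-yl]but-3-en-1-ol
Product: 4 (4S)-4-[(1R)-1-[(4-methoxybenzyl)oxy]but-3-en-1-yl]-2,2-dimethyl-1,3-dioxolane
Conditions: NaH, PMBCl, Bu4NI (cat.), DMF, 0 °C → rt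
Reagents that add atoms: 4-methoxybenzyl chloride, COc1ccc(CCl)cc1
Why: Williamson etherification of the secondary alkoxide; the PMB ether cannot migrate, is a poor β-leaving group and is later removed under neutral conditions.

Step 4
Reactants: 4 (4S)-4-[(1R)-1-[(4-methoxybenzyl)oxy]but-3-en-1-yl]-2,2-dimethyl-1,3-dioxolane
Product: 5 (2S,3R)-3-[(4-methoxybenzyl)oxy]hex-5-ene-1,2-diol
Conditions: AcOH/H2O (4:1), 40 °C
Reagents that add atoms: none
Why: Mild acid hydrolysis of the terminal acetonide; PMB ether and alkene are stable to aqueous acetic acid.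

Step 5
Reactants: 5 (2S,3R)-3-[(4-methoxybenzyl)oxy]hex-5-ene-1,2-diol; 6 1-(triphenylphosphoranylidene)propan-2-one
Product: 8 (3E,5S,6R)-5-hydroxy-6-[(4-methoxybenzyl)oxy]nona-3,8-dien-2-one, via (2R,3R)-2-hydroxy-3-[(4-methoxybenzyl)oxy]hex-5-enal 7 (not isolated)
Conditions: TEMPO (cat.), PhI(OAc)2, CH2Cl2, rt; then 6, 40 °C
Reagents that add atoms: none
Why: One-pot oxoammonium oxidation, selective for the primary hydroxyl of a 1,2-diol, then Wittig reaction of the α-hydroxy aldehyde with the stabilised ylide to give the E-enone (C10=C1); the non-basic medium should keep C9 from epimerising.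

Step 6
Reactants: 8 (3E,5S,6R)-5-hydroxy-6-[(4-methoxybenzyl)oxy]nona-3,8-dien-2-one; 9 tiglic acid
Product: 10 (3E,5S,6R)-6-[(4-methoxybenzyl)oxy]-2-oxonona-3,8-dien-5-yl (2E)-2-methylbut-2-enoate
Conditions: DCC, DMAP (cat.), CH2Cl2, 0 °C → rt
Reagents that add atoms: none
Why: Steglich esterification of the allylic C9 hydroxyl; the tiglate is the future dienophile and brings C4, C5, C6, C14 and C15.

Step 7
Reactants: 10 (3E,5S,6R)-6-[(4-methoxybenzyl)oxy]-2-oxonona-3,8-dien-5-yl (2E)-2-methylbut-2-enoate
Product: 11 (3E,5S,6R)-6-[(4-methoxybenzyl)oxy]-2,8-dioxonon-3-en-5-yl (2E)-2-methylbut-2-enoate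
Conditions: PdCl2 (cat.), CuCl (cat.), O2 (1 atm), DMF/H2O (7:1), rt
Reagents that add atoms: water, O
Why: Wacker oxidation of the only electron-rich alkene with Markovnikov selectivity gives the C11 methyl ketone; the enone and enoate alkenes are electron-poor and should not react.

Step 8
Reactants: 11 (3E,5S,6R)-6-[(4-methoxybenzyl)oxy]-2,8-dioxonon-3-en-5-yl (2E)-2-methylbut-2-enoate
Product: 12 (3E,5S,6R)-6-[(4-methoxybenzyl)oxy]-7-(2-methyl-1,3-dioxolan-2-yl)-2-oxohept-3-en-5-yl (2E)-2-methylbut-2-enoate
Conditions: (TMSOCH2)2, TMSOTf (cat.), CH2Cl2, −78 °C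
Reagents that add atoms: 1,2-bis(trimethylsilyloxy)ethane, C[Si](C)(C)OCCO[Si](C)(C)C
Why: Low-temperature ketalisation with the bis-silyl ether of the diol converts the saturated ketone; the conjugated ketone is much less electrophilic and should remain.

Step 9
Reactants: 12 (3E,5S,6R)-6-[(4-methoxybenzyl)oxy]-7-(2-methyl-1,3-dioxolan-2-yl)-2-oxohept-3-en-5-yl (2E)-2-methylbut-2-enoate
Product: 13 (3E,5S,6R)-2-[(tert-butyldimethylsilyl)oxy]-6-[(4-methoxybenzyl)oxy]-7-(2-methyl-1,3-dioxolan-2-yl)hepta-1,3-dien-5-yl (2E)-2-methylbut-2-enoate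
Conditions: TBSOTf, Et3N, CH2Cl2, −78 → 0 °C
Reagents that add atoms: tert-butyldimethylsilyl trifluoromethanesulfonate, CC(C)(C)[Si](C)(C)OS(=O)(=O)C(F)(F)F
Why: Soft enolisation at the methyl group of the silyl-activated enone gives the cross-conjugated 2-silyloxydiene; ketal and ester tolerate the silyl triflate at low temperature and γ-deprotonation at C9 is not expected under these kinetic conditions.

Step 10
Reactants: 13 (3E,5S,6R)-2-[(tert-butyldimethylsilyl)oxy]-6-[(4-methoxybenzyl)oxy]-7-(2-methyl-1,3-dioxolan-2-yl)hepta-1,3-dien-5-yl (2E)-2-methylbut-2-enoate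
Product: 14 (3S,3aS,7S,7aR)-5-[(tert-butyldimethylsilyl)oxy]-3-[(1R)-1-[(4-methoxybenzyl)oxy]-2-(2-methyl-1,3-dioxolan-2-yl)ethyl]-7,7a-dimethyl-3a,6,7,7a-tetrahydroisobenzofuran-1(3H)-one
Conditions: PhMe (0.01 M), BHT (cat.), Et3N (cat.), 170 °C, sealed tube
Reagents that add atoms: none
Why: A concerted, suprafacial [4+2] cycloaddition of the known lactone-forming class (type 1 intramolecular Diels–Alder of an ester-tethered 1,3,8-nonatriene), here with a 2-silyloxydiene and a trisubstituted enoate; the CH2 terminus of the enol ether (C3), the most electron-rich diene carbon, attacks the enoate β-position C4 while C10 joins the α-carbon C5, so electronic preference and tether geometry ask for the same regiochemistry. Ring A closes in the cycloaddition itself as a cyclohexene with the C1=C2 silyl enol ether; the γ-lactone closes as a consequence, because the chain C9–O9–C6 already links C10 to C5. C4 and C5 take their relation from the E geometry of the tiglate, so C14 and C15 become cis. C10 relative to C5 follows from the tether carbonyl lying endo under the diene, which places both methyl groups exo and gives the cis ring fusion (C14 cis to H10); the exo-tether mode would push both methyl groups under the diene and lead to the more strained trans-fused lactone. The absolute sense comes from C9 in the tether: in the endo transition state its two free substituents take one site close to H1 and one pointing away from the diene, the C8 chain takes the remote site and H9 the one near H1 (minimal allylic 1,3-strain), and this exposes the diene face that gives the 9S/10S relation with C8 on the convex face. The step thus needs endo (cis-fusion) selectivity and diene-face selectivity, the first secured by the short ester tether and the exo methyl groups, the second by the C9 stereocentre. The reactive s-cis ester rotamer is the minor one, hence the high temperature and dilution; BHT and a trace of base protect the silyl dienol ether.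

Step 11
Reactants: 14 (3S,3aS,7S,7aR)-5-[(tert-butyldimethylsilyl)oxy]-3-[(1R)-1-[(4-methoxybenzyl)oxy]-2-(2-methyl-1,3-dioxolan-2-yl)ethyl]-7,7a-dimethyl-3a,6,7,7a-tetrahydroisobenzofuran-1(3H)-one
Product: 15 (3S,3aS,7S,7aR)-5-[(tert-butyldimethylsilyl)oxy]-3-[(1R)-1-[(4-methoxybenzyl)oxy]-2-(2-methyl-1,3-dioxolan-2-yl)ethyl]-7,7a-dimethyl-1,3,3a,6,7,7a-hexahydroisobenzofuran-1-ol (both C1 epimers)
Conditions: i-Bu2AlH, CH2Cl2, −78 °C; aq. KNaC4H4O6
Reagents that add atoms: none
Why: Partial reduction of the γ-lactone to the lactol, whose tetrahedral O–Al(i-Bu)2 adduct is stable at −78 °C; the lactol is the masked C6 aldehyde, and silyl enol ether, ketal and PMB ether are inert.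

Step 12
Reactants: 15 (3S,3aS,7S,7aR)-5-[(tert-butyldimethylsilyl)oxy]-3-[(1R)-1-[(4-methoxybenzyl)oxy]-2-(2-methyl-1,3-dioxolan-2-yl)ethyl]-7,7a-dimethyl-1,3,3a,6,7,7a-hexahydroisobenzofuran-1-ol
Product: 16 (3S,3aS,7S,7aR)-1-hydroxy-3-[(1R)-1-[(4-methoxybenzyl)oxy]-3-oxobutyl]-7,7a-dimethylhexahydroisobenzofuran-5(3H)-one
Conditions: 1 M aq. HCl, THF, rt
Reagents that add atoms: water, O
Why: Aqueous acid hydrolyses the dioxolane (C11 ketone) and the silyl enol ether (C2 ketone, protonation at C1); neither ketone has an epimerisable stereocentre here, and the PMB ether and the lactol should survive dilute acid.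

Step 13
Reactants: 16 (3S,3aS,7S,7aR)-1-hydroxy-3-[(1R)-1-[(4-methoxybenzyl)oxy]-3-oxobutyl]-7,7a-dimethylhexahydroisobenzofuran-5(3H)-one
Product: 18 (4S,4aS,7R,8S,8aS)-6-acetyl-8-hydroxy-7-[(4-methoxybenzyl)oxy]-4,4a-dimethyl-3,4,4a,7,8,8a-hexahydronaphthalen-2(1H)-one, via β-hydroxy ketone aldol adduct 17 (not isolated)
Conditions: pyrrolidine, AcOH, PhMe, 60 °C
Reagents that add atoms: none
Why: Amine/acid-mediated intramolecular aldol condensation on the ring-opened lactol: only C7 can reach the non-enolisable C6 aldehyde through a six-membered transition state (C12 would give an eight-membered ring, C1 and C3 four-membered rings), and dehydration to the conjugated enone is the one irreversible channel, whereas ketone–ketone additions involving C2 are reversible. The C8 alkoxy group is a poor leaving group in the buffered medium, so β-elimination should lag behind ring closure; no stereocentre is created in the isolated product.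

Step 14
Reactants: 18 (4S,4aS,7R,8S,8aS)-6-acetyl-8-hydroxy-7-[(4-methoxybenzyl)oxy]-4,4a-dimethyl-3,4,4a,7,8,8a-hexahydronaphthalen-2(1H)-one
Product: 19 (4S,4aR,6S,7R,8S,8aS)-6-acetyl-8-hydroxy-7-[(4-methoxybenzyl)oxy]-4,4a-dimethyloctahydronaphthalen-2(1H)-one
Conditions: [Ir(cod)(PCy3)(py)]PF6 (cat.), H2 (1 atm), CH2Cl2, rt
Reagents that add atoms: none
Why: Hydroxyl-directed hydrogenation: the homoallylic C9 hydroxyl binds the cationic iridium complex and H2 is delivered to the face of C6=C7 that carries O9 and O8, so H7 ends up cis to both oxygens and the acetyl group trans to O8, as required; the C2 ketone and PMB ether are not affected.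

Step 15
Reactants: 19 (4S,4aR,6S,7R,8S,8aS)-6-acetyl-8-hydroxy-7-[(4-methoxybenzyl)oxy]-4,4a-dimethyloctahydronaphthalen-2(1H)-one; 9 tiglic acid
Product: 21 (4S,4aR,6S,7R,8S,8aS)-6-acetyl-7-[(4-methoxybenzyl)oxy]-4,4a-dimethyl-8-{[(2E)-2-methylbut-2-enoyl]oxy}octahydronaphthalen-2(1H)-one, via tiglic 2,4,6-trichlorobenzoic anhydride 20 (not isolated)
Conditions: 9, 2,4,6-Cl3C6H2COCl, Et3N, THF, rt; then 19, DMAP, PhMe, rt → 40 °C
Reagents that add atoms: none
Why: Yamaguchi esterification of the hindered C9 hydroxyl through the mixed anhydride and DMAP acyl transfer; any bridged hemiketal between O9 and the C2 ketone is in equilibrium with the open hydroxy ketone and is drained by acylation.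

Step 16
Reactants: 21 (4S,4aR,6S,7R,8S,8aS)-6-acetyl-7-[(4-methoxybenzyl)oxy]-4,4a-dimethyl-8-{[(2E)-2-methylbut-2-enoyl]oxy}octahydronaphthalen-2(1H)-one
Product: 22 (4S,4aR,6S,7R,8S,8aS)-6-acetyl-2,2-(ethylenedioxy)-7-[(4-methoxybenzyl)oxy]-4,4a-dimethyl-8-{[(2E)-2-methylbut-2-enoyl]oxy}decahydronaphthalene
Conditions: (TMSOCH2)2, TMSOTf (cat.), CH2Cl2, −78 → −40 °C
Reagents that add atoms: 1,2-bis(trimethylsilyloxy)ethane, C[Si](C)(C)OCCO[Si](C)(C)C
Why: Kinetic ketalisation: the ring ketone C2, flanked by two methylene groups, should react before the α-branched acetyl group C11, the same discrimination used for 3,20-diketones of the pregnane series; with O9 acylated no hydroxyl can intercept the oxocarbenium ion.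

Step 17
Reactants: 22 (4S,4aR,6S,7R,8S,8aS)-6-acetyl-2,2-(ethylenedioxy)-7-[(4-methoxybenzyl)oxy]-4,4a-dimethyl-8-{[(2E)-2-methylbut-2-enoyl]oxy}decahydronaphthalene
Product: 23 (4S,4aR,6R,7R,8S,8aS)-2,2-(ethylenedioxy)-7-[(4-methoxybenzyl)oxy]-4,4a-dimethyl-8-{[(2E)-2-methylbut-2-enoyl]oxy}-6-(prop-1-en-2-yl)decahydronaphthalene
Conditions: CH2Br2, Zn, TiCl4, THF/CH2Cl2, 0 °C → rt
Reagents that add atoms: dibromomethane, BrCBr
Why: Lombardo–Takai methylenation, a non-basic reagent that converts ketones in the presence of esters and does not enolise C11, so C7 is not epimerised and the C8 alkoxy group is not eliminated.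

Step 18
Reactants: 23 (4S,4aR,6R,7R,8S,8aS)-2,2-(ethylenedioxy)-7-[(4-methoxybenzyl)oxy]-4,4a-dimethyl-8-{[(2E)-2-methylbut-2-enoyl]oxy}-6-(prop-1-en-2-yl)decahydronaphthalene
Product: 24 (4S,4aR,6R,7R,8S,8aS)-2,2-(ethylenedioxy)-7-hydroxy-4,4a-dimethyl-8-{[(2E)-2-methylbut-2-enoyl]oxy}-6-(prop-1-en-2-yl)decahydronaphthalene
Conditions: DDQ, CH2Cl2/pH 7 buffer, 0 °C → rt
Reagents that add atoms: none
Why: Oxidative cleavage of the PMB ether (benzylic hydride abstraction, hydrolysis of the hemiacetal); the neutral medium should keep the tiglate from migrating to the freed O8, and the 1,1-disubstituted alkene and the ketal are inert.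

Step 19
Reactants: 24 (4S,4aR,6R,7R,8S,8aS)-2,2-(ethylenedioxy)-7-hydroxy-4,4a-dimethyl-8-{[(2E)-2-methylbut-2-enoyl]oxy}-6-(prop-1-en-2-yl)decahydronaphthalene; 25 (R)-2-methylbutanoic acid
Product: 26 (4S,4aR,6R,7R,8S,8aS)-2,2-(ethylenedioxy)-4,4a-dimethyl-7-{[(2R)-2-methylbutanoyl]oxy}-8-{[(2E)-2-methylbut-2-enoyl]oxy}-6-(prop-1-en-2-yl)decahydronaphthalene
Conditions: 25, DCC, DMAP (cat.), CH2Cl2, 0 °C → rt
Reagents that add atoms: none
Why: Steglich esterification; carbodiimide activation with catalytic DMAP does not pass through a ketene, so the α-stereocentre of the acid should be retained, and the step follows step 18 directly to forestall acyl migration.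

Step 20
Reactants: 26 (4S,4aR,6R,7R,8S,8aS)-2,2-(ethylenedioxy)-4,4a-dimethyl-7-{[(2R)-2-methylbutanoyl]oxy}-8-{[(2E)-2-methylbut-2-enoyl]oxy}-6-(prop-1-en-2-yl)decahydronaphthalene
Product: 27 (4S,4aR,6R,7R,8S,8aS)-4,4a-dimethyl-7-{[(2R)-2-methylbutanoyl]oxy}-8-{[(2E)-2-methylbut-2-enoyl]oxy}-6-(prop-1-en-2-yl)octahydronaphthalen-2(1H)-one (CNP0312791.1)
Conditions: 1 M aq. HCl, THF, rt
Reagents that add atoms: water, O
Why: Mild hydrolysis of the dioxolane frees the C2 ketone; both esters and the isopropenyl group should tolerate dilute aqueous acid at room temperature, and no stereocentre is α to C2.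

## Compound list

1 | 2-deoxy-L-ribose | O=CC[C@@H](O)[C@@H](O)CO | starting material
2 | (2S,3R)-hex-5-ene-1,2,3-triol | C=CC[C@@H](O)[C@@H](O)CO | intermediate
3 | (1R)-1-[(4S)-2,2-dimethyl-1,3-dioxolan-4-yl]but-3-en-1-ol | C=CC[C@@H](O)[C@@H]1COC(C)(C)O1 | intermediate
4 | (4S)-4-[(1R)-1-[(4-methoxybenzyl)oxy]but-3-en-1-yl]-2,2-dimethyl-1,3-dioxolane | C=CC[C@@H](OCc1ccc(OC)cc1)[C@@H]1COC(C)(C)O1 | intermediate
5 | (2S,3R)-3-[(4-methoxybenzyl)oxy]hex-5-ene-1,2-diol | C=CC[C@@H](OCc1ccc(OC)cc1)[C@@H](O)CO | intermediate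
6 | 1-(triphenylphosphoranylidene)propan-2-one | CC(=O)C=P(c1ccccc1)(c1ccccc1)c1ccccc1 | starting material
7 | (2R,3R)-2-hydroxy-3-[(4-methoxybenzyl)oxy]hex-5-enal | C=CC[C@@H](OCc1ccc(OC)cc1)[C@@H](O)C=O | intermediate
8 | (3E,5S,6R)-5-hydroxy-6-[(4-methoxybenzyl)oxy]nona-3,8-dien-2-one | C=CC[C@@H](OCc1ccc(OC)cc1)[C@@H](O)/C=C/C(C)=O | intermediate
9 | tiglic acid | C/C=C(\C)C(=O)O | starting material
10 | (3E,5S,6R)-6-[(4-methoxybenzyl)oxy]-2-oxonona-3,8-dien-5-yl (2E)-2-methylbut-2-enoate | C=CC[C@@H](OCc1ccc(OC)cc1)[C@@H](OC(=O)/C(C)=C/C)/C=C/C(C)=O | intermediate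
11 | (3E,5S,6R)-6-[(4-methoxybenzyl)oxy]-2,8-dioxonon-3-en-5-yl (2E)-2-methylbut-2-enoate | CC(=O)C[C@@H](OCc1ccc(OC)cc1)[C@@H](OC(=O)/C(C)=C/C)/C=C/C(C)=O | intermediate
12 | (3E,5S,6R)-6-[(4-methoxybenzyl)oxy]-7-(2-methyl-1,3-dioxolan-2-yl)-2-oxohept-3-en-5-yl (2E)-2-methylbut-2-enoate | CC1(C[C@@H](OCc2ccc(OC)cc2)[C@@H](OC(=O)/C(C)=C/C)/C=C/C(C)=O)OCCO1 | intermediate
13 | (3E,5S,6R)-2-[(tert-butyldimethylsilyl)oxy]-6-[(4-methoxybenzyl)oxy]-7-(2-methyl-1,3-dioxolan-2-yl)hepta-1,3-dien-5-yl (2E)-2-methylbut-2-enoate | C=C(O[Si](C)(C)C(C)(C)C)/C=C/[C@H](OC(=O)/C(C)=C/C)[C@@H](CC1(C)OCCO1)OCc1ccc(OC)cc1 | intermediate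
14 | (3S,3aS,7S,7aR)-5-[(tert-butyldimethylsilyl)oxy]-3-[(1R)-1-[(4-methoxybenzyl)oxy]-2-(2-methyl-1,3-dioxolan-2-yl)ethyl]-7,7a-dimethyl-3a,6,7,7a-tetrahydroisobenzofuran-1(3H)-one | O=C1[C@@]2(C)[C@H](C=C(O[Si](C)(C)C(C)(C)C)C[C@@H]2C)[C@H](O1)[C@@H](CC3(C)OCCO3)OCc4ccc(OC)cc4 | intermediate
15 | lactol of 14, 1,3,3a,6,7,7a-hexahydroisobenzofuran-1-ol (both C1 epimers) | OC1[C@@]2(C)[C@H](C=C(O[Si](C)(C)C(C)(C)C)C[C@@H]2C)[C@H](O1)[C@@H](CC3(C)OCCO3)OCc4ccc(OC)cc4 | intermediate
16 | (3S,3aS,7S,7aR)-1-hydroxy-3-[(1R)-1-[(4-methoxybenzyl)oxy]-3-oxobutyl]-7,7a-dimethylhexahydroisobenzofuran-5(3H)-one | OC1[C@@]2(C)[C@H](CC(=O)C[C@@H]2C)[C@H](O1)[C@@H](CC(C)=O)OCc3ccc(OC)cc3 | intermediate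
17 | aldol adduct: 6-acetyl-5,8-dihydroxy-7-[(4-methoxybenzyl)oxy]-4,4a-dimethyloctahydronaphthalen-2(1H)-one (C6 and C7 of the decalin not defined) | CC(=O)C1C(O)[C@@]2(C)[C@H](CC(=O)C[C@@H]2C)[C@H](O)[C@@H]1OCc3ccc(OC)cc3 | intermediate
18 | (4S,4aS,7R,8S,8aS)-6-acetyl-8-hydroxy-7-[(4-methoxybenzyl)oxy]-4,4a-dimethyl-3,4,4a,7,8,8a-hexahydronaphthalen-2(1H)-one | CC(=O)C1=C[C@@]2(C)[C@H](CC(=O)C[C@@H]2C)[C@H](O)[C@@H]1OCc3ccc(OC)cc3 | intermediate
19 | (4S,4aR,6S,7R,8S,8aS)-6-acetyl-8-hydroxy-7-[(4-methoxybenzyl)oxy]-4,4a-dimethyloctahydronaphthalen-2(1H)-one | CC(=O)[C@H]1C[C@@]2(C)[C@H](CC(=O)C[C@@H]2C)[C@H](O)[C@@H]1OCc3ccc(OC)cc3 | intermediate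
20 | tiglic 2,4,6-trichlorobenzoic anhydride | C/C=C(\C)C(=O)OC(=O)c1c(Cl)cc(Cl)cc1Cl | intermediate
21 | (4S,4aR,6S,7R,8S,8aS)-6-acetyl-7-[(4-methoxybenzyl)oxy]-4,4a-dimethyl-8-{[(2E)-2-methylbut-2-enoyl]oxy}octahydronaphthalen-2(1H)-one | CC(=O)[C@H]1C[C@@]2(C)[C@H](CC(=O)C[C@@H]2C)[C@H](OC(=O)/C(C)=C/C)[C@@H]1OCc3ccc(OC)cc3 | intermediate
22 | C2 ethylene ketal of 21 | CC(=O)[C@H]1C[C@@]2(C)[C@H](CC3(OCCO3)C[C@@H]2C)[C@H](OC(=O)/C(C)=C/C)[C@@H]1OCc4ccc(OC)cc4 | intermediate
23 | (4S,4aR,6R,7R,8S,8aS)-2,2-(ethylenedioxy)-7-[(4-methoxybenzyl)oxy]-4,4a-dimethyl-8-{[(2E)-2-methylbut-2-enoyl]oxy}-6-(prop-1-en-2-yl)decahydronaphthalene | C=C(C)[C@H]1C[C@@]2(C)[C@H](CC3(OCCO3)C[C@@H]2C)[C@H](OC(=O)/C(C)=C/C)[C@@H]1OCc4ccc(OC)cc4 | intermediate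
24 | (4S,4aR,6R,7R,8S,8aS)-2,2-(ethylenedioxy)-7-hydroxy-4,4a-dimethyl-8-{[(2E)-2-methylbut-2-enoyl]oxy}-6-(prop-1-en-2-yl)decahydronaphthalene | C=C(C)[C@H]1C[C@@]2(C)[C@H](CC3(OCCO3)C[C@@H]2C)[C@H](OC(=O)/C(C)=C/C)[C@@H]1O | intermediate
25 | (R)-2-methylbutanoic acid | CC[C@@H](C)C(=O)O | starting material
26 | C2 ethylene ketal of the target | C=C(C)[C@H]1C[C@@]2(C)[C@H](CC3(OCCO3)C[C@@H]2C)[C@H](OC(=O)/C(C)=C/C)[C@@H]1OC(=O)[C@H](C)CC | intermediate
27 | (4S,4aR,6R,7R,8S,8aS)-4,4a-dimethyl-7-{[(2R)-2-methylbutanoyl]oxy}-8-{[(2E)-2-methylbut-2-enoyl]oxy}-6-(prop-1-en-2-yl)octahydronaphthalen-2(1H)-one | C=C(C)[C@H]1C[C@@]2(C)[C@H](CC(=O)C[C@@H]2C)[C@H](OC(=O)/C(C)=C/C)[C@@H]1OC(=O)[C@H](C)CC | target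

## Step count and least certain steps

Total: 20 steps. Longest linear sequence: 20 steps (1 → 27).

Step 10 (key step). The cycloaddition may be too slow, since the dienophile is trisubstituted and the reactive s-cis ester rotamer is the minor one; at the temperature needed the silyl dienol ether may then decompose or tiglic acid may be eliminated. Closure through the exo-tether mode or on the other diene face would give the wrong C5/C10 or C9/C10 relation. Fallback, from 8 and back at 16: ring A is made by the intermolecular counterpart. Alcohol 8 is silylated (Et3SiCl, imidazole) to the triethylsilyl ether of 8 F1, which is taken through the same Wacker oxidation to the diketone F2 and the same ketalisation to the ketal F3. TBSOTf/Et3N converts F3 into the silyloxydiene F4. A Lewis-acid-promoted Diels–Alder reaction with (E)-2-methylbut-2-enal (Me2AlCl, CH2Cl2, −78 °C, aldehyde endo) gives the cyclohexene carbaldehyde F5, in which C6 is already at the aldehyde level. Aqueous HCl in THF removes both silyl groups and the ketal, and the hydroxy aldehyde closes to lactol 16. The diene face is then set by the C9 silyloxy stereocentre alone, which is the weak point of this variant.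

Step 13. The C7 enol or enamine may expel the C8 alkoxy group by β-elimination faster than it closes the ring, the lactol may be reluctant to open, or the free C2 ketone may divert the nucleophile into reversible side equilibria. Fallback, from 16 and back at 18: C–C bond formation and elimination are separated. Under protic acid (camphorsulfonic acid, PhMe, 60 °C) the lactol ionises to the cyclic oxocarbenium ion, which is attacked by the more substituted enol of the C11 ketone to give the oxygen-bridged ketone F6 (a 7-oxabicyclo[2.2.1]heptane with O9 still bound to C6). DBU then opens the strained bridge by β-elimination toward C6 and gives 18.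

Step 14. Face selectivity may be poor if coordination of the C9 hydroxyl is outcompeted (hemiketal formation with C2, shielding by the C8 ether), or the electron-poor trisubstituted alkene may be reduced too slowly. Fallback, from 18 and back at 21: conjugate reduction with [(Ph3P)CuH]6 in PhMe gives 19 together with its C7 epimer F7. The mixture is acylated as in step 15, giving 21 and the C7 epimer of 21 F8. Treatment with DBU equilibrates C7 toward 21, whose acetyl group is equatorial; with O9 acylated no hemiketal can favour the wrong epimer.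

Step 16. The two saturated ketones may not be discriminated well enough, because a ketal at C2 suffers a syn-axial interaction in either chair form of the cis-decalin. Fallback, from 19 and back at 27: O9 is used as an internal protecting group for C2. Alcohol 19 in MeOH with pyridinium p-toluenesulfonate should give the bridged methyl ketal F9 (C2 bonded to O9 and OMe; the trans-disposed C11 ketone cannot take part). Methylenation with CH2Br2/Zn/TiCl4 gives the isopropenyl ketal F10, and dilute aqueous HCl in THF reopens it to the hydroxy ketone F11. Yamaguchi acylation with 9 gives the O9 tiglate F12, DDQ gives the O8 alcohol F13, and esterification with 25 (DCC, DMAP) gives 27 directly, with no final deprotection.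

## Further compounds

F1 | step 10 | O9-triethylsilyl ether of 8, (3E,5S,6R)-6-[(4-methoxybenzyl)oxy]-5-[(triethylsilyl)oxy]nona-3,8-dien-2-one | C=CC[C@@H](OCc1ccc(OC)cc1)[C@@H](O[Si](CC)(CC)CC)/C=C/C(C)=O
F2 | step 10 | (3E,5S,6R)-6-[(4-methoxybenzyl)oxy]-5-[(triethylsilyl)oxy]non-3-ene-2,8-dione | CC(=O)C[C@@H](OCc1ccc(OC)cc1)[C@@H](O[Si](CC)(CC)CC)/C=C/C(C)=O
F3 | step 10 | (3E,5S,6R)-6-[(4-methoxybenzyl)oxy]-7-(2-methyl-1,3-dioxolan-2-yl)-5-[(triethylsilyl)oxy]hept-3-en-2-one | CC1(C[C@@H](OCc2ccc(OC)cc2)[C@@H](O[Si](CC)(CC)CC)/C=C/C(C)=O)OCCO1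
F4 | step 10 | 2-(tert-butyldimethylsilyloxy)diene from F3 | C=C(O[Si](C)(C)C(C)(C)C)/C=C/[C@H](O[Si](CC)(CC)CC)[C@@H](CC1(C)OCCO1)OCc1ccc(OC)cc1
F5 | step 10 | (1R,2S,6S)-4-[(tert-butyldimethylsilyl)oxy]-1,6-dimethyl-2-[(1S,2R)-2-[(4-methoxybenzyl)oxy]-3-(2-methyl-1,3-dioxolan-2-yl)-1-[(triethylsilyl)oxy]propyl]cyclohex-3-ene-1-carbaldehyde | O=C[C@@]1(C)[C@H](C=C(O[Si](C)(C)C(C)(C)C)C[C@@H]1C)[C@H](O[Si](CC)(CC)CC)[C@@H](CC2(C)OCCO2)OCc3ccc(OC)cc3
F6 | step 13 | oxygen-bridged aldol product of 16 (O9 bonded to C6; C6 and C7 not defined) | CC(=O)C1C2[C@@]3(C)[C@H](CC(=O)C[C@@H]3C)[C@H](O2)[C@@H]1OCc4ccc(OC)cc4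
F7 | step 14 | C7 epimer of 19 | CC(=O)[C@@H]1C[C@@]2(C)[C@H](CC(=O)C[C@@H]2C)[C@H](O)[C@@H]1OCc3ccc(OC)cc3
F8 | step 14 | C7 epimer of 21 | CC(=O)[C@@H]1C[C@@]2(C)[C@H](CC(=O)C[C@@H]2C)[C@H](OC(=O)/C(C)=C/C)[C@@H]1OCc3ccc(OC)cc3
F9 | step 16 | bridged methyl ketal of 19 (C2 bonded to O9 and OMe) | CC(=O)[C@H]1C[C@@]2(C)[C@H](C[C@]3(OC)C[C@@H]2C)[C@H](O3)[C@@H]1OCc4ccc(OC)cc4
F10 | step 16 | bridged methyl ketal with C7 isopropenyl group | C=C(C)[C@H]1C[C@@]2(C)[C@H](C[C@]3(OC)C[C@@H]2C)[C@H](O3)[C@@H]1OCc4ccc(OC)cc4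
F11 | step 16 | (4S,4aR,6R,7R,8S,8aS)-8-hydroxy-7-[(4-methoxybenzyl)oxy]-4,4a-dimethyl-6-(prop-1-en-2-yl)octahydronaphthalen-2(1H)-one | C=C(C)[C@H]1C[C@@]2(C)[C@H](CC(=O)C[C@@H]2C)[C@H](O)[C@@H]1OCc3ccc(OC)cc3
F12 | step 16 | O9 tiglate of F11 | C=C(C)[C@H]1C[C@@]2(C)[C@H](CC(=O)C[C@@H]2C)[C@H](OC(=O)/C(C)=C/C)[C@@H]1OCc3ccc(OC)cc3
F13 | step 16 | (4S,4aR,6R,7R,8S,8aS)-7-hydroxy-4,4a-dimethyl-8-{[(2E)-2-methylbut-2-enoyl]oxy}-6-(prop-1-en-2-yl)octahydronaphthalen-2(1H)-one | C=C(C)[C@H]1C[C@@]2(C)[C@H](CC(=O)C[C@@H]2C)[C@H](OC(=O)/C(C)=C/C)[C@@H]1O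
A1 | alternative 1 | cis-decalin with C7 acetyl, C8/C9 acetonide, C2 ketal | CC(=O)[C@H]1C[C@@]2(C)[C@H](CC3(OCCO3)C[C@@H]2C)[C@H](OC4(C)C)[C@@H]1O4
A2 | alternative 1 | 5-methylene ring-A precursor with tethered α-methylene ketone | CC(=O)C(=C)[C@H]1OC(C)(C)O[C@H]1[C@H]2CC3(OCCO3)C[C@H](C)C2=C
A3 | alternative 2 | cis-fused enedione (C8 enone, C4 ketone, C2 silyl ether) | C1=C[C@@]2(C)[C@H](C[C@H](O[Si](C)(C)C(C)(C)C)CC2=O)CC1=O
A4 | alternative 2 | 5-[(tert-butyldimethylsilyl)oxy]-2-methylcyclohex-2-en-1-one | CC1=CC[C@H](O[Si](C)(C)C(C)(C)C)CC1=O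
A5 | alternative 2 | (E)-1-methoxy-3-(trimethylsilyloxy)buta-1,3-diene | CO/C=C/C(=C)O[Si](C)(C)C
A6 | alternative 3 | cis-decalin with C9 hydroxyl, C8 silyl ether, C7 isopropenyl | C=C(C)[C@H]1C[C@@]2(C)[C@H](CC(=O)C[C@@H]2C)[C@H](O)[C@@H]1O[Si](C)(C)C(C)(C)C
A7 | alternative 3 | ring-A enone with tethered C9 aldehyde | C=C(C)[C@@H](C[C@@]1(C)C=CC(=O)C[C@@H]1C)[C@@H](O[Si](C)(C)C(C)(C)C)C=O
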